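**Plan**
1. Retrosynthetic cuts, in order: the two benzyl esters and the O-acetyl group; C8–O (hydration of C7=C8); C11–C12 and C9=C11 (borane homologation, methylenation), back to a C9 enone; then the C3–C4 bond of ring A.
2. Enabling feature: C4 of ring A (C1–C2–C3–C4–C5–C10) is quaternary and bears an oxidised one-carbon branch, C18, next to the C3 methylene. Returning C3 from C4 to C18 makes C18 a ring member and turns ring A into the seven-membered ring C1–C2–C3–C18–C4–C5–C10 carrying a C4–C18 epoxide.
3. The cycloheptene is cut at C4=C18 (ring-closing metathesis) and at C10–C1 and C10–C20 (two enolate alkylations). This leaves (R)-carvone, whose ring is ring B with C17, the C9 oxygen, C7=C8 and the C4/C19 isopropenyl group already in place.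
4. Forward order: ring B (given) → seven-membered ring → contraction to ring A with C18 pushed out as an aldehyde → C11–C13 chain on C9 → oxygen on C8 → acetate and free acids.
5. Stereochemistry: C5 comes from carvone, and C10 from alkylation anti to the isopropenyl group. C4 comes from α-epoxidation plus stereospecific inversion in the 1,2-shift, C9 from α-face hydroboration, and C8 from α-face oxygen capture. The last three are steered by the axial C20 methyl group.

Key step: step 5

Remark: labdane numbering is used for every compound (C17 on C8, C18 α and C19 β on C4, C20 on C10, side chain C11–C13), and α is the face opposite to C20. In 5, 6, F1 and F2 the future carboxyl carbon C18 is a member of the seven-membered ring. Compound 2 is drawn as its trans epimer, but either C10 epimer serves.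

Step 1
Reactants: 1 (R)-(−)-carvone
Product: 2 trans-6-methylcarvone
Conditions: LiN(iPr)2, THF, −78 °C; MeI, −78 → 0 °C
Reagents that add atoms: iodomethane, CI
Why: Kinetic α′-deprotonation of the enone and SN2 enolate alkylation put C20 on C10; this centre is planarised again in step 2, so its configuration does not matter, and C5 is carried over from the chiral pool.

Step 2
Reactants: 2 trans-6-methylcarvone; 3 5-iodopent-1-ene
Product: 4 6-methyl-6-(pent-4-enyl)carvone (pentenyl chain trans to isopropenyl)
Conditions: LiN(iPr)2, THF, −78 → 0 °C; 3, DMPU, −78 °C → rt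
Reagents that add atoms: none
Why: In this second enolate alkylation the C5 isopropenyl group turns pseudo-axial to escape allylic strain with C20, so the iodide is attacked on the opposite (α) face, which sets quaternary C10 with C20 β and C1 α.

Step 3
Reactants: 4 6-methyl-6-(pent-4-enyl)carvone
Product: 5 trans-fused bicyclo[5.4.0]undecadienone (C4=C18 in the seven-membered ring)
Conditions: second-generation Grubbs catalyst RuCl2(=CHPh)(PCy3)(H2IMes) (5 mol %), CH2Cl2 (0.002 M), reflux
Reagents that add atoms: none
Why: Ring-closing metathesis joins the terminal alkene to the isopropenyl group, which sit trans-diequatorial on C10 and C5 and so close a trans-fused cycloheptene with a trisubstituted C4=C18 bond, while the electron-poor enone bond stays out and no stereocentre is formed.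

Step 4
Reactants: 5 trans-fused bicyclo[5.4.0]undecadienone
Product: 6 4α,18α-epoxide of 5
Conditions: mCPBA, CH2Cl2, 0 °C
Reagents that add atoms: 3-chloroperoxybenzoic acid, O=C(OO)c1cccc(Cl)c1
Why: Prilezhaev epoxidation picks the electron-rich C4=C18 alkene over the enone and should attack the α face, away from the axial C20 methyl that covers the β face, which sets C4 (O α, C19 β) and C18.

Step 5
Reactants: 6 4α,18α-epoxide
Product: 7 enone aldehyde (trans-decalin; 4α-CHO, 4β-CH3)
Conditions: MeAl(OC6H2-4-Br-2,6-tBu2)2 (MABR, 2 equiv, from AlMe3 and 2 ArOH), CH2Cl2, −78 → −40 °C; H2O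
Reagents that add atoms: none
Why: The bulky aluminium Lewis acid binds the epoxide oxygen and lengthens the C4–O bond at the tertiary carbon, and as charge builds at C4 the ring bond C3–C18 swings across the β face so that C3 bonds to C4 and C18 folds out of the ring as the aluminium-bound aldehyde; this is the Meinwald rearrangement in its alkyl-shift (semipinacol) mode, known for trisubstituted epoxides and for 1-methylcycloalkene oxides, which give 1-methylcycloalkanecarbaldehydes one ring size smaller. Ring A is closed in its final size by this suprafacial 1,2-shift, a 7 → 6 contraction in which the C3–C18 σ bond displaces oxygen at C4 from the rear without any external nucleophile. C4 is the only stereocentre formed and it is fixed by stereospecific inversion at the epoxide carbon: oxygen leaves from α and C3 enters from β, so C19 stays β (axial) and C18 ends α (equatorial), the arrangement that methylation of a C4 ester enolate would not deliver. C–O cleavage is regioselective because C4 is tertiary and C18 secondary. The step needs migration of C3 rather than of the C18 hydrogen (which would keep the ring and give the 18-ketone), and three things favour it: the 2,6-di-tert-butylaryloxide ligands penalise the rotamer that aligns C18–H with the empty orbital because it presses O–Al against C19 and C5, a cycloheptane can reach the near-perpendicular endocyclic torsion that aligns C3–C18, and contraction releases seven-ring strain. The hindered C9 enone only ties up Lewis acid reversibly, which the second equivalent covers, and the low temperature protects the quaternary aldehyde.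

Step 6
Reactants: 7 enone aldehyde
Product: 8 enone 18-carboxylic acid
Conditions: NaClO2, NaH2PO4, 2-methylbut-2-ene, tBuOH–H2O, rt
Reagents that add atoms: sodium chlorite, [Na+].[O-]Cl=O
Why: Pinnick oxidation converts the hindered, non-enolisable aldehyde into the acid under buffered conditions that leave the enone and all stereocentres untouched.

Step 7
Reactants: 8 enone 18-carboxylic acid
Product: 9 enone 18-benzyl ester
Conditions: BnBr, K2CO3, DMF, rt
Reagents that add atoms: benzyl bromide, BrCc1ccccc1
Why: SN2 O-alkylation of the carboxylate avoids any attack at the hindered C18 carbonyl and installs an ester that can be removed later under neutral conditions.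

Step 8
Reactants: 9 enone 18-benzyl ester
Product: 10 7,9(11)-diene 18-benzyl ester
Conditions: Ph3PCH3Br, KOtBu, toluene, 90 °C
Reagents that add atoms: methyltriphenylphosphonium bromide, C[P+](c1ccccc1)(c1ccccc1)c1ccccc1.[Br-]
Why: Wittig methylenation, known for 2,6,6-trisubstituted cyclohex-2-enones, turns C9=O into the exocyclic C9=C11 bond, the neopentyl-type ester is inert to the ylide, and no stereocentre is formed.

Step 9
Reactants: 10 7,9(11)-diene 18-benzyl ester; 11 benzyl bromoacetate
Product: 13 dibenzyl 14,15,16-trinorlabd-7-ene-13,18-dioate, via alkylborane 12 (not isolated)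
Conditions: 9-BBN, THF, 0 → 50 °C; then 11, KOC6H3-2,6-tBu2, THF, 0 °C → rt
Reagents that add atoms: 9-borabicyclo[3.3.1]nonane, [H]B1C2CCCC1CCC2 (boron and its ring stay in 12 only)
Why: Hydroboration followed by organoborane alkylation of an α-bromo ester enolate (ate complex, 1,2-shift of C11 from boron to carbon with loss of bromide, protonolysis by the phenol): 9-BBN adds only to the 1,1-disubstituted C9=C11 bond with boron on C11 and delivers hydrogen to C9 from the α face opposite the adjacent axial C20, which sets 9α-H and the equatorial β side chain.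

Step 10
Reactants: 13 dibenzyl 14,15,16-trinorlabd-7-ene-13,18-dioate
Product: 14 dibenzyl 8α-hydroxy-14,15,16-trinorlabdane-13,18-dioate
Conditions: Mn(dpm)3 (10 mol %), PhSiH3, O2 (1 atm), iPrOH–CH2Cl2, 0 °C → rt
Reagents that add atoms: dioxygen, O=O
Why: Mukaiyama hydration (hydrogen atom transfer to C7, capture of the tertiary C8 radical by O2, reduction of the peroxide) gives Markovnikov regiochemistry, and oxygen should enter from the α (equatorial) side because the β lobe is 1,3-diaxial to C20, giving 8α-OH with C17 axial.

Step 11
Reactants: 14 dibenzyl 8α-hydroxy-14,15,16-trinorlabdane-13,18-dioate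
Product: 15 dibenzyl 8α-acetoxy-14,15,16-trinorlabdane-13,18-dioate
Conditions: AcCl, PhNMe2, CH2Cl2, 0 °C → rt
Reagents that add atoms: acetyl chloride, CC(=O)Cl
Why: O-acylation with acetyl chloride and a weak amine base is the established way to esterify hindered tertiary 8α-hydroxylabdanes without elimination, the low alkoxide level holds back δ-lactonisation onto the C13 ester, and C8 keeps its configuration because the C–O bond is not broken.

Step 12
Reactants: 15 dibenzyl 8α-acetoxy-14,15,16-trinorlabdane-13,18-dioate
Product: 16 8α-acetoxy-14,15,16-trinorlabdane-13,18-dioic acid (CNP0196050.1)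
Conditions: H2 (1 atm), Pd/C, EtOAc, rt
Reagents that add atoms: none
Why: Catalytic hydrogenolysis frees both acids, including the hindered C18 one, under neutral conditions that spare the tertiary acetate, which acidic or basic ester cleavage would endanger.

**Compound list**
1 | (R)-(−)-carvone | CC1=CC[C@@H](C(C)=C)CC1=O | starting material
2 | trans-6-methylcarvone (10α-CH3 drawn; C10 epimers both usable) | CC1=CC[C@@H](C(C)=C)[C@H](C)C1=O | intermediate
3 | 5-iodopent-1-ene | C=CCCCI | starting material
4 | 6-methyl-6-(pent-4-enyl)carvone; 5α-H, 10β-CH3, 10α-pentenyl (trans to isopropenyl) | CC1=CC[C@@H](C(C)=C)[C@](C)(CCCC=C)C1=O | intermediate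
5 | 3,4a,9-trimethyl-1,4a,5,6,7,9a-hexahydro-4H-benzo[7]annulen-4-one, trans-fused; 5α-H, 10β-CH3, C4(CH3)=C18H in the seven-membered ring | CC1=CC[C@@H]2[C@](C)(CCCC=C2C)C1=O | intermediate
6 | 4α,18α-epoxide of 5 (C19 β, 18-H β) | CC1=CC[C@@H]2[C@](C)(CCC[C@H]3O[C@@]23C)C1=O | intermediate
7 | enone aldehyde: trans-decalin, 4α-CHO (C18), 4β-CH3 (C19), 5α-H, 10β-CH3, C7=C8(CH3)–C9=O | CC1=CC[C@@H]2[C@](C)(CCC[C@@]2(C)C=O)C1=O | intermediate
8 | enone 18-carboxylic acid (as 7, 4α-COOH) | CC1=CC[C@@H]2[C@](C)(CCC[C@@]2(C)C(=O)O)C1=O | intermediate
9 | enone 18-benzyl ester | CC1=CC[C@@H]2[C@](C)(CCC[C@@]2(C)C(=O)OCc3ccccc3)C1=O | intermediate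
10 | 7,9(11)-diene 18-benzyl ester (C9=C11H2) | CC1=CC[C@@H]2[C@](C)(CCC[C@@]2(C)C(=O)OCc3ccccc3)C1=C | intermediate
11 | benzyl bromoacetate | O=C(CBr)OCc1ccccc1 | starting material
12 | alkylborane: 9α-H, 9β-CH2–(9-BBN) | CC1=CC[C@@H]2[C@](C)(CCC[C@@]2(C)C(=O)OCc3ccccc3)[C@H]1CB4C5CCCC4CCC5 | intermediate
13 | dibenzyl 14,15,16-trinorlabd-7-ene-13,18-dioate | CC1=CC[C@@H]2[C@](C)(CCC[C@@]2(C)C(=O)OCc3ccccc3)[C@H]1CCC(=O)OCc4ccccc4 | intermediate
14 | dibenzyl 8α-hydroxy-14,15,16-trinorlabdane-13,18-dioate | O[C@]1(C)CC[C@@H]2[C@](C)(CCC[C@@]2(C)C(=O)OCc3ccccc3)[C@H]1CCC(=O)OCc4ccccc4 | intermediate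
15 | dibenzyl 8α-acetoxy-14,15,16-trinorlabdane-13,18-dioate | CC(=O)O[C@]1(C)CC[C@@H]2[C@](C)(CCC[C@@]2(C)C(=O)OCc3ccccc3)[C@H]1CCC(=O)OCc4ccccc4 | intermediate
16 | 8α-acetoxy-14,15,16-trinorlabdane-13,18-dioic acid | CC(=O)O[C@]1(C)CC[C@@H]2[C@](C)(CCC[C@@]2(C)C(=O)O)[C@H]1CCC(=O)O | target

Total step count: 12. Longest linear sequence: 12.

**Steps most likely to fail**

Step 5. Hydride migration from C18 may compete with migration of C3, or a free C4 cation may erode the stereospecificity. The fallback sets out from epoxide 6 and comes back at benzyl ester 9, and it still contracts the same ring. SbF5 (cat.) in toluene at −78 °C steers the Meinwald rearrangement fully to hydride shift and gives the ring-retained 4-methyl-18-ketone F1. SO2Cl2 in CH2Cl2 chlorinates through the more substituted enol from the open α face to give the 4α-chloro ketone F2. A Favorskii rearrangement with NaOCH2Ph in Et2O (non-polar medium) then follows. The C3 enolate displaces chloride from the rear to a C3–C4–C18 cyclopropanone, and this opens toward the less substituted C3 carbanion. The result is 9 with the same C4 configuration.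

Step 9. The 1,2-shift of the hindered C11 group from boron may be slow, or a cyclooctyl B–C bond may migrate instead. The fallback sets out from alkylborane 12 and comes back at 13. Oxidation with NaBO3·4H2O gives the C11 primary alcohol F3. Dess–Martin periodinane gives the C11 aldehyde F4, whose C9 centre can settle in the equatorial β arrangement. Horner–Wadsworth–Emmons olefination with benzyl (diethoxyphosphoryl)acetate and NaH gives the (E)-enoate F5. Conjugate reduction with [(Ph3P)CuH]6 leaves C7=C8 and both benzyl esters intact and delivers 13.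

Step 10. Facial selectivity in the capture of the planar C8 radical may be poor, and the δ-hydroxy ester formed may lactonise in the next step. The fallback sets out from 13 and comes back at 16, replacing steps 10–12.
- mCPBA, which discriminates between faces more strongly than O2 does, gives the 7α,8α-epoxide F6.
- LiAlH4 in THF at reflux delivers hydride to the secondary C7 and reduces both esters, giving the 8α,13,18-triol F7.
- AcCl/PhNMe2 gives the triacetate F8.
- K2CO3 in MeOH removes only the two primary acetates and gives the 8α-acetoxy-13,18-diol F9.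
- Jones oxidation (CrO3, H2SO4, acetone, 0 °C) takes both primary alcohols to the acids of 16.

**Further compounds**
F1 | step 5 | ring-retained 4-methyl-18-ketone (seven-membered ring; 4β-H drawn, epimerisable) | CC1=CC[C@@H]2[C@](C)(CCCC(=O)[C@H]2C)C1=O
F2 | step 5 | 4α-chloro-4β-methyl-18-ketone | CC1=CC[C@@H]2[C@](C)(CCCC(=O)[C@@]2(C)Cl)C1=O
F3 | step 9 | C11 primary alcohol (9β-CH2OH, 18-benzyl ester) | CC1=CC[C@@H]2[C@](C)(CCC[C@@]2(C)C(=O)OCc3ccccc3)[C@H]1CO
F4 | step 9 | C11 aldehyde (9β-CHO, 18-benzyl ester) | CC1=CC[C@@H]2[C@](C)(CCC[C@@]2(C)C(=O)OCc3ccccc3)[C@H]1C=O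
F5 | step 9 | (E)-11-enoate dibenzyl ester | CC1=CC[C@@H]2[C@](C)(CCC[C@@]2(C)C(=O)OCc3ccccc3)[C@H]1/C=C/C(=O)OCc4ccccc4
F6 | step 10 | 7α,8α-epoxide of 13 | O1[C@@H]2C[C@@H]3[C@](C)(CCC[C@@]3(C)C(=O)OCc4ccccc4)[C@@H](CCC(=O)OCc5ccccc5)[C@]12C
F7 | step 10 | 14,15,16-trinorlabdane-8α,13,18-triol | O[C@]1(C)CC[C@@H]2[C@](C)(CCC[C@@]2(C)CO)[C@H]1CCCO
F8 | step 10 | 8α,13,18-triacetate | CC(=O)O[C@]1(C)CC[C@@H]2[C@](C)(CCC[C@@]2(C)COC(C)=O)[C@H]1CCCOC(C)=O
F9 | step 10 | 8α-acetoxy-14,15,16-trinorlabdane-13,18-diol | CC(=O)O[C@]1(C)CC[C@@H]2[C@](C)(CCC[C@@]2(C)CO)[C@H]1CCCO
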